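## Structural features

1. The target is the (9Z)-hexadec-9-enoate of (3R)-β,β-caroten-3-ol. Ring A (C1–C6: gem-dimethyl at C1, acyloxy at C3, methyl at C5, C5=C6 double bond) and the unoxidised ring B (C1'–C6') are joined through their fully substituted trigonal carbons C6 and C6' by an all-E C22 chain (C7–C15, C15'–C7') with nine double bonds and methyl groups at C9, C13, C13' and C9'.
2. C3 is the only stereocentre (R). No other stereocentre stands next to it, and its ring neighbours C2 and C4 are both CH2 groups that differ only one atom further out (C1 quaternary, C5 trigonal), so reagent control alone has little to work with.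
3. Without the C3 substituent the C40 hydrocarbon would be C2-symmetric about C15=C15'. The real difficulty is therefore constitutional: two almost identical ends must be told apart without statistical mixtures, and eleven conjugated double bonds must end up all-E.
4. The fragile groups are the undecaene (oxygen, light, acid, radicals, long heating), the ester (the alkoxide or hydroxide bases of ylide chemistry) and the isolated 9Z alkene of the acyl chain. That alkene would not survive the iodine- or radical-mediated equilibration commonly used to repair polyene geometry.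
5. The most hindered bond is C6–C7, because C6 is flanked by the quaternary C1 and the methyl-bearing C5.
6. The key step exploits this atom. C6 of ring A maps onto a ketone carbonyl and hence onto an enol triflate, and an alkenyl–palladium bond at C6 has no β-hydrogen (C1 carries none, C5 is trigonal), so it can persist through a slow transmetalation.
7. Everything beyond C7 (C8 to ring B, thirty carbons with all geometry in place) coincides with a commercial apocarotenal. Forming C6–C7 last therefore distinguishes the two ends by construction, makes no new double bond inside the chromophore, and lets the ester and the 9Z alkene enter before the polyene is touched.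

## Logic of the disconnections

**14 ⇒ 10 + 13.** The bond cut is the C6–C7 single bond that ties ring A to the chain. It is the only bond whose removal leaves on one side every element that makes the target unsymmetrical and base-sensitive (C3 stereocentre, ester, 9Z alkene), and on the other side the complete chromophore with ring B. The gain is a split of 56 carbons into 25 and 31, with no chromophore double bond left to make. The demand is a C(sp2)–C(sp2) coupling at a tetrasubstituted alkene carbon next to a quaternary centre, with retention at C7=C8, under conditions that spare an ester, an isolated Z alkene and an undecaene. In one sentence, the route is the palladium-catalysed union of 10 at C6 with 13 at C7 as the last step.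

**13 ⇒ 11 (through 12).** The C7=C8 double bond is cut so that C7 leaves together with boron as a one-carbon reagent. The gain is that 11 is bought with thirty of the thirty-one carbons, ring B and eight chain double bonds of fixed geometry. The demand is 1,2-addition to a weakly electrophilic polyenal and an E-selective elimination without free strong base.

**10 ⇒ 7 + 8 (through 9).** The acyl C–O bond is cut, not the C3–O bond. The ester and the 9Z alkene are thus installed on a robust C9 ring and never on the polyene. The demand is acylation with retention at C3 in the presence of the enol sulfonate group.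

**7 ⇒ 6 ⇒ 4 (through 5).** The O–S bond of the enol sulfonate is cut, which turns C5=C6 back into a C6 ketone with one hydrogen on C5. Only one enolate is possible, so the position of the ring double bond is unambiguous. The demand is a strong base, which an ester at C3 would not survive. This is the reason for the temporary silyl ether and for its removal in 6 ⇒ 7. The stereocentre at C5 is erased in this step.

**4 ⇒ 3 ⇒ 2.** After the O–Si bond, the C3–H bond is cut. The C3 stereocentre is set by 1,3-relay from the C5 methyl stereocentre and the axial C1 methyl. This replaces a hard enantioface problem with a diastereoface problem whose errors can be removed as diastereomers. The demand is site selectivity between two ketones and attack from one face.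

**2 ⇒ 1.** The C4–H and C5–H bonds are cut. An achiral, flat enedione remains. The demand is enantioface-selective hydrogen addition to its only C=C bond.

## Other disconnections considered

**Alternative 1:** (the first that comes to mind) Cut the acyl C–O bond to (3R)-β,β-caroten-3-ol A1, then cut C11=C12 of A1.
- The forward key step is a Wittig olefination of 12'-apo-β-caroten-12'-al A3 with the ylide of [(2E,4E)-5-[(4R)-4-hydroxy-2,6,6-trimethylcyclohex-1-en-1-yl]-3-methylpenta-2,4-dien-1-yl]triphenylphosphonium bromide A2, followed by acylation with 8.
- A2 needs C7–C11 grown on the same ring ketone over many steps: addition to the hindered carbonyl, dehydration, partial reduction, vinyl addition and salt formation. A3 is itself the product of an earlier olefination.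
- The new double bond lies in the middle of the chromophore. A semi-stabilised ylide is under kinetic control there and an E/Z mixture must be expected, so an equilibration would be needed.
- Alkoxide bases exclude the ester, so acylation moves to the end and the polyene passes through more operations. Equilibration after acylation would endanger the 9Z alkene.
- The chosen plan makes no chromophore double bond and handles the polyene only twice.

**Alternative 2:** Cut the central C15=C15' bond into two C20 halves.
- The forward key step is a Ramberg–Bäcklund contraction of the unsymmetrical sulfone retinyl (3R)-3-(tert-butyldimethylsilyloxy)retinyl sulfone A4. One half would come from all-E-retinol A5.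
- The sulfur tether gives perfect cross-selectivity and fragments of equal size.
- Against this, the oxygenated half still needs eleven chain carbons built onto the ring.
- Pentaenyl allylic electrophiles ionise easily and lose a proton or rearrange.
- The halogenating, strongly basic medium of the contraction is hostile to a polyene and excludes the ester.
- The episulfone collapse is not inherently E-selective at C15=C15'.
- More steps and more polyene handling follow than in the chosen plan.

**Alternative 3:** Cut both ring–chain bonds, C6–C7 and C6'–C7'.
- 8,8'-Diapocarotene-8,8'-dial A6 would be converted to the C22 bis(pinacol boronate) A7, which would be coupled with 10 and with 2,6,6-trimethylcyclohex-1-en-1-yl trifluoromethanesulfonate A8.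
- The two termini of A7 are homotopic and too far apart for the first coupling to deactivate the second. A statistical set of mono- and double-coupled products must be expected.
- The hindered coupling would also have to succeed twice.
- Compound 11 already holds ring B and its C6'–C7' bond, so the chosen plan keeps the idea but removes the statistics and one hindered coupling.

Key step: step 8

Remark on the chemistry: carotenoid numbering is used for 11–14. Locants C1, C2, C4 and C6 of the cyclohexanones 2–4 correspond to carotenoid C6, C1, C3 and C5. Compound 11 is taken as the commercial all-E material, whose aldehyde carbon becomes C8 of 14. All work with 11–14 is done under argon in dim light.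

## Steps

**Step 1**
Reactants: 1 2,6,6-trimethylcyclohex-2-ene-1,4-dione (ketoisophorone)
Product: 2 (6R)-2,2,6-trimethylcyclohexane-1,4-dione
Conditions: Old Yellow Enzyme 2 (ene-reductase of Saccharomyces cerevisiae), NADP+ (cat.), glucose dehydrogenase, D-glucose, phosphate buffer pH 7, 30 °C
Reagents that add atoms: none
Why: Biocatalytic asymmetric alkene reduction (ene-reductase of the Old Yellow Enzyme family): reduced flavin delivers hydride and an active-site tyrosine the proton in a net trans addition across the doubly activated C2=C3 bond, and the fixed binding mode of 1 should give the (R) configuration at the methyl-bearing carbon. The two carbonyl groups are not substrates of this enzyme, and crystalline 2 can be recrystallised to raise its enantiomeric purity.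

**Step 2**
Reactants: 2 (6R)-2,2,6-trimethylcyclohexane-1,4-dione
Product: 3 (4R,6R)-4-hydroxy-2,2,6-trimethylcyclohexan-1-one (hydroxy group trans to the 6-methyl group)
Conditions: LiBH(s-Bu)3 (1.05 equiv), THF, −78 °C; then H2O2, NaOH aq., 0 °C
Reagents that add atoms: none
Why: Diastereoselective ketone reduction under steric approach control: C1=O is shielded by the quaternary C2 and the tertiary C6, so only C4=O reacts, and in the chair with the 6-methyl equatorial the axial methyl on C2 blocks the axial trajectory, so the bulky borohydride should attack equatorially and give the axial (4R) alcohol trans to the 6-methyl, as in the 3,3,5-trimethylcyclohexanone model. Any product of attack from the other face is a diastereomer at this stage only and is removed here by crystallisation or chromatography.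

**Step 3**
Reactants: 3 (4R,6R)-4-hydroxy-2,2,6-trimethylcyclohexan-1-one
Product: 4 (4R,6R)-4-[(tert-butyldimethylsilyl)oxy]-2,2,6-trimethylcyclohexan-1-one
Conditions: TBSCl, imidazole, DMF, rt
Reagents that add atoms: tert-butyldimethylsilyl chloride, CC(C)(C)[Si](C)(C)Cl
Why: Standard silylation of a secondary alcohol; the silyl ether has no acidic C–H and withstands the amide base of step 4, which an ester at this oxygen would not.

**Step 4**
Reactants: 4 (4R,6R)-4-[(tert-butyldimethylsilyl)oxy]-2,2,6-trimethylcyclohexan-1-one
Product: 6 (4R)-4-[(tert-butyldimethylsilyl)oxy]-2,6,6-trimethylcyclohex-1-en-1-yl trifluoromethanesulfonate, via lithium enolate 5 (not isolated)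
Conditions: LiN(i-Pr)2 (1.3 equiv), THF, −78 to 0 °C; PhNTf2 (1.3 equiv), 0 °C to rt; then H2O
Reagents that add atoms: N-phenylbis(trifluoromethanesulfonimide), O=S(=O)(C(F)(F)F)N(c1ccccc1)S(=O)(=O)C(F)(F)F; lithium diisopropylamide, [Li]N(C(C)C)C(C)C (lithium of 5 only)
Why: Enolate O-triflation: C6 carries the only α-hydrogen of 4, so deprotonation can give only 5, and sulfonyl transfer from PhNTf2 to the enolate oxygen gives the tetrasubstituted enol triflate. The C6 stereocentre has done its work and is erased, while C4 is separated from the enolate carbon by a CH2 group, so neither epimerisation nor E1cB loss of silanolate is open.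

**Step 5**
Reactants: 6 (4R)-4-[(tert-butyldimethylsilyl)oxy]-2,6,6-trimethylcyclohex-1-en-1-yl trifluoromethanesulfonate
Product: 7 (4R)-4-hydroxy-2,6,6-trimethylcyclohex-1-en-1-yl trifluoromethanesulfonate
Conditions: HF·pyridine, pyridine, THF, 0 °C to rt
Reagents that add atoms: none
Why: Fluoride-driven cleavage of the Si–O bond in a weakly acidic medium; enol triflates tolerate HF·pyridine, whereas strongly basic fluoride sources could attack sulfur. The C–O bond at the stereocentre is not involved.

**Step 6**
Reactants: 7 (4R)-4-hydroxy-2,6,6-trimethylcyclohex-1-en-1-yl trifluoromethanesulfonate; 8 (9Z)-hexadec-9-enoic acid (palmitoleic acid)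
Product: 10 (1R)-3,5,5-trimethyl-4-{[(trifluoromethyl)sulfonyl]oxy}cyclohex-3-en-1-yl (9Z)-hexadec-9-enoate, via O-acylisourea 9 (not isolated)
Conditions: DCC, DMAP (cat.), CH2Cl2, 0 °C to rt
Reagents that add atoms: N,N'-dicyclohexylcarbodiimide, C(=NC1CCCCC1)=NC1CCCCC1 (atoms of 9 only)
Why: Steglich esterification: the carbodiimide activates 8 as 9 and DMAP shuttles the acyl group to the secondary alcohol. Only the acyl C–O bond is formed, so (R) is retained, and neither the 9Z alkene nor the enol triflate reacts with these reagents.

**Step 7**
Reactants: 11 all-E-8'-apo-β-caroten-8'-al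
Product: 13 2-[(1E,3E,5E,7E,9E,11E,13E,15E,17E)-3,7,12,16-tetramethyl-18-(2,6,6-trimethylcyclohex-1-en-1-yl)octadeca-1,3,5,7,9,11,13,15,17-nonaen-1-yl]-4,4,5,5-tetramethyl-1,3,2-dioxaborolane, via lithium alkoxide adduct 12 (not isolated)
Conditions: CH2(Bpin)2 (1.2 equiv), lithium 2,2,6,6-tetramethylpiperidide (1.15 equiv), THF, 0 °C; then 11, −78 °C to rt, dark; then H2O
Reagents that add atoms: bis(pinacolato)borylmethane, CC1(C)OB(CB2OC(C)(C)C(C)(C)O2)OC1(C)C; lithium 2,2,6,6-tetramethylpiperidide, [Li]N1C(C)(C)CCCC1(C)C (lithium of 12 only)
Why: Boron–Wittig olefination: lithiated CH2(Bpin)2 adds 1,2 to the aldehyde to give 12, and syn B–O elimination from the rotamer that keeps the chain and the remaining boryl group apart should give the E alkenylboronate. The boron-stabilised carbanion is fully formed before 11 is added, so no free amide base meets the polyenal, and the methyl group on C9 adds to the steric bias for E.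

**Step 8**
Reactants: 10 (1R)-3,5,5-trimethyl-4-{[(trifluoromethyl)sulfonyl]oxy}cyclohex-3-en-1-yl (9Z)-hexadec-9-enoate; 13 all-E C31 nonaenyl pinacol boronate
Product: 14 (3R)-β,β-caroten-3-yl (9Z)-hexadec-9-enoate (target)
Conditions: Pd(OAc)2 (5 mol %), SPhos (2-dicyclohexylphosphino-2',6'-dimethoxybiphenyl, 10 mol %), K3PO4 (3 equiv), degassed THF/H2O 10:1, 40 °C, argon, dark
Reagents that add atoms: none
Why: Suzuki–Miyaura alkenyl–alkenyl cross-coupling, the closest known reaction type being the coupling of hindered 2,6,6-trimethylcyclohexenyl triflates with dienyl- to tetraenylboron or -tin reagents in retinoid chemistry. Mechanism: the monoligated zerovalent palladium–SPhos species inserts into the C6–O bond of 10, phosphate or hydroxide replaces the non-coordinating triflate on divalent palladium, the Pd–O unit takes over the C7 alkenyl group of 13 through a B–O–Pd bridge, and reductive elimination forms the C6–C7 σ bond. The step closes no ring and creates no stereocentre; C3 lies three bonds from the reacting carbon and is a spectator, so (R) is carried through. Both alkenyl partners react with retention, so the position of C5=C6 is fixed by the triflate and the 7E geometry by 13, and no double bond inside the chromophore is made or broken. The hindrance at C6 is tolerated because the alkenylpalladium stage has no β-hydrogen (C1 is quaternary, C5 trigonal) and cannot decay by β-hydride elimination while it waits for transmetalation, the incoming C7 is an unhindered CH terminus, and crowding at palladium accelerates the final reductive elimination. The chemoselectivity needed is C–OTf over ester, isolated 9Z alkene and polyene: only the triflate undergoes oxidative addition, the absence of palladium hydrides leaves the 9Z alkene in place, and K3PO4 in a mostly organic medium at 40 °C should spare a lipophilic secondary ester. The pinacol ester releases the labile polyenylboronic acid only slowly, which should hold protodeboronation and homocoupling down. End differentiation is complete by construction, since ring B is present only in 13 and ring A only in 10.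

## Compound list

1 | 2,6,6-trimethylcyclohex-2-ene-1,4-dione | CC1=CC(=O)CC(C)(C)C1=O | starting material
2 | (6R)-2,2,6-trimethylcyclohexane-1,4-dione | C[C@@H]1CC(=O)CC(C)(C)C1=O | intermediate
3 | (4R,6R)-4-hydroxy-2,2,6-trimethylcyclohexan-1-one | C[C@@H]1C[C@@H](O)CC(C)(C)C1=O | intermediate
4 | (4R,6R)-4-[(tert-butyldimethylsilyl)oxy]-2,2,6-trimethylcyclohexan-1-one | C[C@@H]1C[C@@H](O[Si](C)(C)C(C)(C)C)CC(C)(C)C1=O | intermediate
5 | lithium (4R)-4-[(tert-butyldimethylsilyl)oxy]-2,6,6-trimethylcyclohex-1-en-1-olate | CC1=C(O[Li])C(C)(C)C[C@H](O[Si](C)(C)C(C)(C)C)C1 | intermediate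
6 | (4R)-4-[(tert-butyldimethylsilyl)oxy]-2,6,6-trimethylcyclohex-1-en-1-yl trifluoromethanesulfonate | CC1=C(OS(=O)(=O)C(F)(F)F)C(C)(C)C[C@H](O[Si](C)(C)C(C)(C)C)C1 | intermediate
7 | (4R)-4-hydroxy-2,6,6-trimethylcyclohex-1-en-1-yl trifluoromethanesulfonate | CC1=C(OS(=O)(=O)C(F)(F)F)C(C)(C)C[C@H](O)C1 | intermediate
8 | (9Z)-hexadec-9-enoic acid | CCCCCC/C=C\CCCCCCCC(=O)O | starting material
9 | O-[(9Z)-hexadec-9-enoyl]-N,N'-dicyclohexylisourea | CCCCCC/C=C\CCCCCCCC(=O)OC(=NC1CCCCC1)NC1CCCCC1 | intermediate
10 | (1R)-3,5,5-trimethyl-4-{[(trifluoromethyl)sulfonyl]oxy}cyclohex-3-en-1-yl (9Z)-hexadec-9-enoate | CCCCCC/C=C\CCCCCCCC(=O)O[C@@H]1CC(C)=C(OS(=O)(=O)C(F)(F)F)C(C)(C)C1 | intermediate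
11 | all-E-8'-apo-β-caroten-8'-al | O=C/C(C)=C/C=C/C(C)=C/C=C/C=C(C)/C=C/C=C(C)/C=C/C1=C(C)CCCC1(C)C | starting material
12 | lithium alkoxide of the 1,2-adduct of 11 (OLi on C8, two pinacolboryl groups on C7, C8 unassigned) | [Li]OC(C(B1OC(C)(C)C(C)(C)O1)B1OC(C)(C)C(C)(C)O1)/C(C)=C/C=C/C(C)=C/C=C/C=C(C)/C=C/C=C(C)/C=C/C1=C(C)CCCC1(C)C | intermediate
13 | all-E C31 nonaenyl pinacol boronate (boron on C7) | CC1(C)OB(/C=C/C(C)=C/C=C/C(C)=C/C=C/C=C(C)/C=C/C=C(C)/C=C/C2=C(C)CCCC2(C)C)OC1(C)C | intermediate
14 | (3R)-β,β-caroten-3-yl (9Z)-hexadec-9-enoate | CCCCCC/C=C\CCCCCCCC(=O)O[C@@H]1CC(C)=C(/C=C/C(C)=C/C=C/C(C)=C/C=C/C=C(C)/C=C/C=C(C)/C=C/C2=C(C)CCCC2(C)C)C(C)(C)C1 | target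

## Step count and least certain steps

Total step count: 8. Longest linear sequence: 7 (steps 1–6 and 8). Step 7 is a one-step branch.

**Step 8 (key step).**
- Risk: oxidative addition and transmetalation at the crowded C6 may be slow. Side processes could then win, namely protodeboronation and oxidative homocoupling of the polyenylboron species, S–O cleavage of the triflate by hydroxide, and thermal E/Z drift of the chromophore.
- Fallback: it moves the junction one bond outward to C7=C8. It sets out from 10 and 11, so step 7 is not needed, and comes back at 14.
- Reductive carbonylation of 10 (Pd(PPh3)4, CO, Bu3SnH, LiCl, THF, 50 °C) would give (1R)-4-formyl-3,5,5-trimethylcyclohex-3-en-1-yl (9Z)-hexadec-9-enoate F1. Carbon monoxide is a far smaller partner than a polyenylboron reagent.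
- NaBH4 in MeOH at 0 °C would give (1R)-4-(hydroxymethyl)-3,5,5-trimethylcyclohex-3-en-1-yl (9Z)-hexadec-9-enoate F2.
- PPh3·HBr in CH2Cl2 would give {[(4R)-4-[(9Z)-hexadec-9-enoyloxy]-2,6,6-trimethylcyclohex-1-en-1-yl]methyl}triphenylphosphonium bromide F3.
- One equivalent of NaN(SiMe3)2 at −78 °C removes the more acidic P–CH2 proton rather than an ester α-proton and gives the corresponding triphenylphosphonium ylide F4.
- A Wittig reaction of F4 with 11 would give 14. The 7Z arrangement is strongly destabilised by the ring methyl groups, so E should prevail.

**Step 7.**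
- Risk: the polyenal is a weak electrophile, so addition may be incomplete. The E/Z control of the B–O elimination may erode, and the boronate may lose boron on acidic adsorbents.
- Fallback: it goes through an alkyne. It sets out from 11 and comes back at 13.
- A Colvin rearrangement (Me3SiCHN2, LiN(i-Pr)2, THF, −78 °C to rt) would give the all-E C31 terminal enyne (C7≡C8 in place of the aldehyde) F5.
- Hydroboration of F5 with pinacolborane and catalytic Cp2ZrHCl would give 13. The geometry is then set by syn addition to the only alkyne.

**Step 4.**
- Risk: removal of the single tertiary α-hydrogen next to a very hindered carbonyl may be slow. Unreacted ketone or hydride transfer from the amide base could then compete.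
- Fallback: it generates the same enolate by conjugate hydride addition instead of deprotonation. It needs no protecting group, sets out from 1 and comes back at 10.
- A ketoreductase selective for the unhindered C4=O (glucose and glucose dehydrogenase for recycling) would give (4S)-4-hydroxy-2,6,6-trimethylcyclohex-2-en-1-one F6.
- Steglich acylation of F6 with 8 would give (1S)-3,5,5-trimethyl-4-oxocyclohex-2-en-1-yl (9Z)-hexadec-9-enoate F7.
- LiBH(s-Bu)3 at −78 °C should add hydride to the unsubstituted β-carbon, since the carbonyl is blocked by the gem-dimethyl group. This gives lithium (4R)-4-[(9Z)-hexadec-9-enoyloxy]-2,6,6-trimethylcyclohex-1-en-1-olate F8.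
- PhNTf2 converts F8 into 10.
- This variant is shorter. It is kept in reserve because its stereo-defining step offers no diastereomeric purification and must distinguish two carbonyl groups and the C=C bond.

**Step 2.**
- Risk: the 1,4-dione ring can populate twist-boat forms in which the axial C2 methyl no longer shields one face, so facial selectivity may be poor. Partial enolisation of 2 in the aqueous medium of step 1 would add to the loss of stereochemical purity.
- Fallback: it replaces substrate control by an enzymatic kinetic resolution merged with the acylation. It sets out from 7 and comes back at 10.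
- Immobilised Burkholderia cepacia lipase, 8 and molecular sieves in methyl tert-butyl ether at 40 °C should acylate the (R)-alcohol preferentially. By the empirical size rule for lipases, the larger flank (CH2 next to the quaternary carbon) is also the flank of higher priority.
- The (4S)-4-hydroxy-2,6,6-trimethylcyclohex-1-en-1-yl trifluoromethanesulfonate F9 stays unacylated and is separated.

## Further compounds

F1 | step 8 | (1R)-4-formyl-3,5,5-trimethylcyclohex-3-en-1-yl (9Z)-hexadec-9-enoate | CCCCCC/C=C\CCCCCCCC(=O)O[C@@H]1CC(C)=C(C=O)C(C)(C)C1
F2 | step 8 | (1R)-4-(hydroxymethyl)-3,5,5-trimethylcyclohex-3-en-1-yl (9Z)-hexadec-9-enoate | CCCCCC/C=C\CCCCCCCC(=O)O[C@@H]1CC(C)=C(CO)C(C)(C)C1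
F3 | step 8 | {[(4R)-4-[(9Z)-hexadec-9-enoyloxy]-2,6,6-trimethylcyclohex-1-en-1-yl]methyl}triphenylphosphonium bromide | CCCCCC/C=C\CCCCCCCC(=O)O[C@@H]1CC(C)=C(C[P+](c2ccccc2)(c2ccccc2)c2ccccc2)C(C)(C)C1.[Br-]
F4 | step 8 | triphenylphosphonium ylide of F3 | CCCCCC/C=C\CCCCCCCC(=O)O[C@@H]1CC(C)=C(C=P(c2ccccc2)(c2ccccc2)c2ccccc2)C(C)(C)C1
F5 | step 7 | all-E C31 terminal enyne | C#C/C(C)=C/C=C/C(C)=C/C=C/C=C(C)/C=C/C=C(C)/C=C/C1=C(C)CCCC1(C)C
F6 | step 4 | (4S)-4-hydroxy-2,6,6-trimethylcyclohex-2-en-1-one | O[C@@H]1C=C(C)C(=O)C(C)(C)C1
F7 | step 4 | (1S)-3,5,5-trimethyl-4-oxocyclohex-2-en-1-yl (9Z)-hexadec-9-enoate | CCCCCC/C=C\CCCCCCCC(=O)O[C@@H]1C=C(C)C(=O)C(C)(C)C1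
F8 | step 4 | lithium (4R)-4-[(9Z)-hexadec-9-enoyloxy]-2,6,6-trimethylcyclohex-1-en-1-olate | CCCCCC/C=C\CCCCCCCC(=O)O[C@@H]1CC(C)=C(O[Li])C(C)(C)C1
F9 | step 2 | (4S)-4-hydroxy-2,6,6-trimethylcyclohex-1-en-1-yl trifluoromethanesulfonate | CC1=C(OS(=O)(=O)C(F)(F)F)C(C)(C)C[C@@H](O)C1
A1 | alternative 1 | (3R)-β,β-caroten-3-ol | O[C@@H]1CC(C)=C(/C=C/C(C)=C/C=C/C(C)=C/C=C/C=C(C)/C=C/C=C(C)/C=C/C2=C(C)CCCC2(C)C)C(C)(C)C1
A2 | alternative 1 | [(2E,4E)-5-[(4R)-4-hydroxy-2,6,6-trimethylcyclohex-1-en-1-yl]-3-methylpenta-2,4-dien-1-yl]triphenylphosphonium bromide | O[C@@H]1CC(C)=C(/C=C/C(C)=C/C[P+](c2ccccc2)(c2ccccc2)c2ccccc2)C(C)(C)C1.[Br-]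
A3 | alternative 1 | 12'-apo-β-caroten-12'-al | O=C/C(C)=C/C=C/C=C(C)/C=C/C=C(C)/C=C/C1=C(C)CCCC1(C)C
A4 | alternative 2 | retinyl (3R)-3-(tert-butyldimethylsilyloxy)retinyl sulfone | CC1=C(/C=C/C(C)=C/C=C/C(C)=C/CS(=O)(=O)C/C=C(C)/C=C/C=C(C)/C=C/C2=C(C)C[C@@H](O[Si](C)(C)C(C)(C)C)CC2(C)C)C(C)(C)CCC1
A5 | alternative 2 | all-E-retinol | OC/C=C(C)/C=C/C=C(C)/C=C/C1=C(C)CCCC1(C)C
A6 | alternative 3 | 8,8'-diapocarotene-8,8'-dial | O=C/C(C)=C/C=C/C(C)=C/C=C/C=C(C)/C=C/C=C(C)/C=O
A7 | alternative 3 | all-E C22 nonaene-1,18-diyl bis(pinacol boronate) | CC1(C)OB(/C=C/C(C)=C/C=C/C(C)=C/C=C/C=C(C)/C=C/C=C(C)/C=C/B2OC(C)(C)C(C)(C)O2)OC1(C)C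
A8 | alternative 3 | 2,6,6-trimethylcyclohex-1-en-1-yl trifluoromethanesulfonate | CC1=C(OS(=O)(=O)C(F)(F)F)C(C)(C)CCC1
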